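**Retrosynthetic overview**
- The target comes from a tri-O-methyl isocoumarin aldehyde by a late ArCHO → ArCO2H oxidation and a global O-demethylation.
- The pyranone ring is the only ring built. Its C4–C4a bond joins the ortho C–H carbon of a 2-aryloxy-4-methoxybenzoic acid (as aryl–Ru) to the α-carbon of a β-keto sulfoxonium ylide made from hexanoyl chloride. The ylide serves as a ketone α-cation (enolonium-type, metal-carbene) equivalent, and lactonisation follows in the same flask.
- The diaryl ether comes from an Ullmann coupling of 2-bromo-4-methoxybenzoic acid with a hindered phenol-aldehyde.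
- The phenol-aldehyde comes from olivetol dimethyl ether by formylation, Dakin-type oxidation and a second formylation.
- Ring order: both benzene rings are bought (ring B from olivetol dimethyl ether, ring A from the bromobenzoic acid); the lactone ring is closed last, in step 6.

Assumption: the target SMILES has no stereocentre and no stereogenic double bond, so the compound is achiral and no stereocontrol is needed.

**Route**

Step 1
Reactants: 1 1,3-dimethoxy-5-pentylbenzene (olivetol dimethyl ether)
Product: 3 2,4-dimethoxy-6-pentylbenzaldehyde, via iminium chloride 2 (not isolated)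
Conditions: POCl3 (1.5 equiv), DMF, 0 → 80 °C; then H2O
Reagents that add atoms: N,N-dimethylformamide, CN(C)C=O; water, O
Why: Vilsmeier–Haack formylation, in which the chloroiminium ion attacks the position para to one OMe, ortho to the other and next to the pentyl chain, the usual major site for 5-alkylresorcinol dimethyl ethers (no stereocentre is formed).

Step 2
Reactants: 3 2,4-dimethoxy-6-pentylbenzaldehyde
Product: 5 2,4-dimethoxy-6-pentylphenol, via aryl formate 4 (not isolated)
Conditions: mCPBA (1.3 equiv), CH2Cl2, 0 °C → rt; aq. Na2S2O3 wash; then K2CO3 (cat.), MeOH, rt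
Reagents that add atoms: meta-chloroperoxybenzoic acid, O=C(OO)c1cccc(Cl)c1
Why: Baeyer–Villiger (Dakin-type) oxidation, in which the electron-rich aryl group migrates in the Criegee adduct to give the aryl formate, which mild methanolysis cleaves to the phenol.

Step 3
Reactants: 5 2,4-dimethoxy-6-pentylphenol
Product: 7 3-hydroxy-4,6-dimethoxy-2-pentylbenzaldehyde, via iminium chloride 6 (not isolated)
Conditions: POCl3 (3 equiv), DMF, 0 → 70 °C; then H2O
Reagents that add atoms: N,N-dimethylformamide, CN(C)C=O; water, O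
Why: Second Vilsmeier–Haack formylation, directed to C5 because that site has the same environment as the one attacked in step 1 (para to one OMe, ortho to the other, beside the pentyl chain), while both positions ortho and the position para to the OH are blocked.

Step 4
Reactants: 7 3-hydroxy-4,6-dimethoxy-2-pentylbenzaldehyde; 8 2-bromo-4-methoxybenzoic acid
Product: 9 2-(3-formyl-4,6-dimethoxy-2-pentylphenoxy)-4-methoxybenzoic acid
Conditions: CuI (10 mol %), picolinic acid (20 mol %), K3PO4 (3 equiv), DMSO, 100 °C; then aq. HCl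
Reagents that add atoms: none
Why: Ullmann-type Cu(I)-catalysed diaryl ether synthesis, helped by the ortho-carboxylate of the bromo acid (ortho effect) and by a ligand system suited to 2,6-disubstituted phenols; the non-enolisable aldehyde is inert to phosphate base.

Step 5
Reactants: 10 hexanoyl chloride; 11 trimethylsulfoxonium iodide
Product: 13 1-[dimethyl(oxo)-λ6-sulfanylidene]heptan-2-one, via dimethylsulfoxonium methylide 12 (not isolated)
Conditions: 11 (3 equiv), KOtBu (3 equiv), THF, reflux, 2 h; then 10, 0 °C → rt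
Reagents that add atoms: none
Why: C-acylation of the Corey–Chaykovsky methylide by the acid chloride, after which a second equivalent of methylide deprotonates the acylsulfoxonium salt to give the bench-stable β-keto sulfoxonium ylide.

Step 6
Reactants: 9 2-(3-formyl-4,6-dimethoxy-2-pentylphenoxy)-4-methoxybenzoic acid; 13 1-[dimethyl(oxo)-λ6-sulfanylidene]heptan-2-one
Product: 15 4,6-dimethoxy-3-[(6-methoxy-1-oxo-3-pentyl-1H-isochromen-8-yl)oxy]-2-pentylbenzaldehyde, via keto acid 14 (not isolated)
Conditions: [RuCl2(p-cymene)]2 (5 mol %), AgSbF6 (20 mol %), NaOAc (50 mol %), CF3CH2OH, 90 °C, N2; then p-TsOH·H2O (20 mol %), 60 °C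
Reagents that add atoms: none
Why: Carboxylate-directed Ru(II) C–H activation/carbene migratory insertion (C–H acylmethylation–annulation): ruthenation at the only free ortho C–H gives a nucleophilic aryl–Ru carbon that captures the ylide, after loss of DMSO, as an electrophilic Ru-carbene, so the ketone α-carbon reacts as an enolonium-type acceptor rather than as an enolate, and the resulting 2-(2-oxoheptyl)benzoic acid cyclodehydrates to the six-membered enol lactone (the B-ring aldehyde has no ortho C–H and stays untouched).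

Step 7
Reactants: 15 4,6-dimethoxy-3-[(6-methoxy-1-oxo-3-pentyl-1H-isochromen-8-yl)oxy]-2-pentylbenzaldehyde
Product: 16 4,6-dimethoxy-3-[(6-methoxy-1-oxo-3-pentyl-1H-isochromen-8-yl)oxy]-2-pentylbenzoic acid
Conditions: NaClO2 (3 equiv), NaH2PO4 (3 equiv), 2-methyl-2-butene (20 equiv), t-BuOH/THF/H2O, 0 °C → rt
Reagents that add atoms: sodium chlorite, [Na+].[O-]Cl=O
Why: Pinnick (Lindgren–Kraus) oxidation, in which chlorous acid adds to the hindered aldehyde and fragments to the acid while the alkene scavenger removes HOCl before it can chlorinate the electron-rich rings or the enol lactone.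

Step 8
Reactants: 16 4,6-dimethoxy-3-[(6-methoxy-1-oxo-3-pentyl-1H-isochromen-8-yl)oxy]-2-pentylbenzoic acid
Product: 17 4,6-dihydroxy-3-[(6-hydroxy-1-oxo-3-pentyl-1H-isochromen-8-yl)oxy]-2-pentylbenzoic acid (target, CNP0439913.0)
Conditions: BBr3 (6 equiv), CH2Cl2, −78 °C → rt; then H2O, 0 °C
Reagents that add atoms: none
Why: Lewis-acid aryl methyl ether cleavage (bromide attacks the O-methyl group of each boron-complexed ether), which leaves the diaryl ether, the isocoumarin lactone and the acid intact at or below room temperature, where decarboxylation of the resorcylic acid is slow.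

**Compound list**

1 | 1,3-dimethoxy-5-pentylbenzene (olivetol dimethyl ether) | CCCCCc1cc(OC)cc(OC)c1 | starting material
2 | [(2,4-dimethoxy-6-pentylphenyl)methylidene]dimethylammonium chloride | CCCCCc1cc(OC)cc(OC)c1C=[N+](C)C.[Cl-] | intermediate
3 | 2,4-dimethoxy-6-pentylbenzaldehyde | CCCCCc1cc(OC)cc(OC)c1C=O | intermediate
4 | 2,4-dimethoxy-6-pentylphenyl formate | CCCCCc1cc(OC)cc(OC)c1OC=O | intermediate
5 | 2,4-dimethoxy-6-pentylphenol | CCCCCc1cc(OC)cc(OC)c1O | intermediate
6 | [(3-hydroxy-4,6-dimethoxy-2-pentylphenyl)methylidene]dimethylammonium chloride | CCCCCc1c(C=[N+](C)C)c(OC)cc(OC)c1O.[Cl-] | intermediate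
7 | 3-hydroxy-4,6-dimethoxy-2-pentylbenzaldehyde | CCCCCc1c(C=O)c(OC)cc(OC)c1O | intermediate
8 | 2-bromo-4-methoxybenzoic acid | COc1ccc(C(=O)O)c(Br)c1 | starting material
9 | 2-(3-formyl-4,6-dimethoxy-2-pentylphenoxy)-4-methoxybenzoic acid | CCCCCc1c(C=O)c(OC)cc(OC)c1Oc1cc(OC)ccc1C(=O)O | intermediate
10 | hexanoyl chloride | CCCCCC(=O)Cl | starting material
11 | trimethylsulfoxonium iodide | C[S+](C)(C)=O.[I-] | starting material
12 | dimethylsulfoxonium methylide | C=S(C)(C)=O | intermediate
13 | 1-[dimethyl(oxo)-λ6-sulfanylidene]heptan-2-one | CCCCCC(=O)C=S(C)(C)=O | intermediate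
14 | 2-(3-formyl-4,6-dimethoxy-2-pentylphenoxy)-4-methoxy-6-(2-oxoheptyl)benzoic acid | CCCCCC(=O)Cc1cc(OC)cc(Oc2c(CCCCC)c(C=O)c(OC)cc2OC)c1C(=O)O | intermediate
15 | 4,6-dimethoxy-3-[(6-methoxy-1-oxo-3-pentyl-1H-isochromen-8-yl)oxy]-2-pentylbenzaldehyde | CCCCCc1cc2cc(OC)cc(Oc3c(CCCCC)c(C=O)c(OC)cc3OC)c2c(=O)o1 | intermediate
16 | 4,6-dimethoxy-3-[(6-methoxy-1-oxo-3-pentyl-1H-isochromen-8-yl)oxy]-2-pentylbenzoic acid | CCCCCc1cc2cc(OC)cc(Oc3c(CCCCC)c(C(=O)O)c(OC)cc3OC)c2c(=O)o1 | intermediate
17 | 4,6-dihydroxy-3-[(6-hydroxy-1-oxo-3-pentyl-1H-isochromen-8-yl)oxy]-2-pentylbenzoic acid | CCCCCc1cc2cc(O)cc(Oc3c(O)cc(O)c(C(=O)O)c3CCCCC)c2c(=O)o1 | target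

**Totals and risks**

Total step count: 8. Longest linear sequence: 7 (steps 1, 2, 3, 4, 6, 7, 8); step 5 is a one-step side branch.

Most likely to fail, first: step 6. The C–H annulation is run on a congested, polyfunctional acid; lactonisation may stall at keto acid 14, or the ylide may O-alkylate the carboxylic acid. The fallback sets out from 9 and comes back at 15. Pd(OAc)2-catalysed carboxylate-directed ortho-iodination (PhI(OAc)2, I2, DMF) gives 2-(3-formyl-4,6-dimethoxy-2-pentylphenoxy)-6-iodo-4-methoxybenzoic acid F1. Coupling of F1 with hept-1-yne (Pd(PPh3)4, ZnCl2, Et3N, DMF, 100 °C) gives 2-(3-formyl-4,6-dimethoxy-2-pentylphenoxy)-6-(hept-1-yn-1-yl)-4-methoxybenzoic acid F2, which cyclises 6-endo-dig in the same pot (or with catalytic AgOTf) to isocoumarin 15.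

Second: step 4. The phenol is flanked by OMe and pentyl, so the Ullmann coupling may be slow or give protodebromination of 8. The fallback sets out from 7 and comes back at 9, using metal-free O-arylation with a diaryliodonium salt, which tolerates heavy ortho substitution. Commercial methyl 2-iodo-4-methoxybenzoate F3 is oxidised (mCPBA, TsOH·H2O, MeCN, 77 °C) and trapped with 1,3,5-trimethoxybenzene to give [5-methoxy-2-(methoxycarbonyl)phenyl](2,4,6-trimethoxyphenyl)iodonium tosylate F4. Phenol 7 with KOtBu and F4 in THF at rt transfers the ester-bearing aryl group selectively and gives methyl 2-(3-formyl-4,6-dimethoxy-2-pentylphenoxy)-4-methoxybenzoate F5. LiOH in THF/H2O then gives acid 9.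

Third: step 3. The risk is regioselectivity (C5 against C3 between the two OMe groups) and consumption of reagent by the free phenol. The fallback sets out from 3 and comes back at 7, introducing the oxygen after the carbon instead of before it. Bromination of aldehyde 3 (NBS, MeCN, 0 °C → rt) para to the 2-OMe gives 3-bromo-4,6-dimethoxy-2-pentylbenzaldehyde F6, whose regioisomer can be removed at this stage. Pd-catalysed hydroxylation of F6 (tBuBrettPhos Pd G3, KOH, dioxane/H2O, 80 °C) then gives phenol-aldehyde 7, so steps 2 and 3 are both bypassed.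

**Further compounds**

F1 | step 6 | 2-(3-formyl-4,6-dimethoxy-2-pentylphenoxy)-6-iodo-4-methoxybenzoic acid | CCCCCc1c(C=O)c(OC)cc(OC)c1Oc1cc(OC)cc(I)c1C(=O)O
F2 | step 6 | 2-(3-formyl-4,6-dimethoxy-2-pentylphenoxy)-6-(hept-1-yn-1-yl)-4-methoxybenzoic acid | CCCCCC#Cc1cc(OC)cc(Oc2c(CCCCC)c(C=O)c(OC)cc2OC)c1C(=O)O
F3 | step 4 | methyl 2-iodo-4-methoxybenzoate (purchased) | COC(=O)c1ccc(OC)cc1I
F4 | step 4 | [5-methoxy-2-(methoxycarbonyl)phenyl](2,4,6-trimethoxyphenyl)iodonium 4-methylbenzenesulfonate | COC(=O)c1ccc(OC)cc1[I+]c1c(OC)cc(OC)cc1OC.Cc1ccc(S(=O)(=O)[O-])cc1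
F5 | step 4 | methyl 2-(3-formyl-4,6-dimethoxy-2-pentylphenoxy)-4-methoxybenzoate | CCCCCc1c(C=O)c(OC)cc(OC)c1Oc1cc(OC)ccc1C(=O)OC
F6 | step 3 | 3-bromo-4,6-dimethoxy-2-pentylbenzaldehyde | CCCCCc1c(Br)c(OC)cc(OC)c1C=O
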